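At 0 °C the free catalyst lasts 26.2 s, far shorter than the 15 min each flask is kept.

    starting material + coupling partner + free catalyst → free catalyst + target (k1 = 23300 M⁻² s⁻¹, Ea1 = 13.0 kJ mol⁻¹)
    second substrate + coupling partner + free catalyst → free catalyst + second product (k2 = 1.06 × 10⁵ M⁻² s⁻¹, Ea2 = 16.0 kJ mol⁻¹)
    target → over-reaction product (k3 = 3.45 × 10⁻⁶ s⁻¹, Ea3 = 87.0 kJ mol⁻¹)
    starting material + target → side product (k4 = 0.0238 M⁻¹ s⁻¹, Ea4 = 43.0 kJ mol⁻¹)
    free catalyst → spent catalyst (k5 = 0.0381 s⁻¹, Ea5 = 75.0 kJ mol⁻¹)
    (constants at 0 °C)

all flasks: second substrate 20.0 mM; free catalyst 24 µM; time 15 min
- gamma: starting material 20 mM (fed, over 3.0 min); coupling partner 20.0 mM; temperature 0 °C; all else is in the flask from the start; the feed brings no volume worth counting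
- alpha: starting material 20 mM; coupling partner 20.0 mM (fed, over 3.0 min); temperature 0 °C; all else is in the flask from the start; the feed brings no volume worth counting
- epsilon: starting material 20 mM; coupling partner 20.0 mM (in portions, 2, over 3.0 min); temperature 0 °C; first portion at the start, last at 3.0 min
- eta: starting material 20 mM; coupling partner 20.0 mM (fed, over 3.0 min); the addition at −30 °C, then warmed to 0 °C; the feed brings no volume worth counting

- in percentages every species weighs as the starting material in it: one side product counts as two
- the constants hold at 0 °C; other temperatures follow from the activation energies

- the flask with the highest share of target in target plus side product ("all alike" if they lie within 1.5 percentage points) (gamma / alpha / epsilon / eta / all alike)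
- share of target in target plus side product at the end, gamma
- share of target in target plus side product at the end, alpha
- share of target in target plus side product at the end, epsilon
- share of target in target plus side product at the end, eta

Two people argue at the board. The doser says the feed is the lever: starting material attacks target, so keep c(starting material) low. The timer answers that with so short a catalyst life, target appears early and then sits beside starting material, so what counts is how long and how warm it sits. I side with the timer.

Target decays at a pseudo-first-order rate, the attack constant times c(starting material), while that concentration stays near its charge. Multiply this rate by the time and it gives 0.428 over the whole run; I call this number the exposure E. The step to over-reaction product gives 0.00311, far less. A fraction exp(−E) of the target survives, and each target lost makes one side product, which counts double. So for target made at the start the share is 1/(2 exp(E) − 1), however much was made, and with the starting material in the flask from the start, as in alpha and epsilon, that gives 48.3%.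

The doser uses the same sum. During the feed, gamma holds on average half the charge, so its exposure falls to 0.386 and its share rises to 51.5%. He ranks gamma first, with eta, dosed like alpha, beside alpha.

The timer replies that in eta the catalyst lasts 25.7 min in the cold, longer than the feed. The exposure of that cold stretch is 0.00829. Taking the warm-up as immediate and counting from it, eta's exposure is 0.343, a saving twice gamma's. My figure for eta is 55.0%, with c(starting material) held at its charge, and that puts eta first.

The forecast takes the timer's side: eta first, with gamma 52.2%, alpha 50.7%, epsilon 51.8% and eta 62.5%. Each of its figures stands above mine, and its ground for putting eta ahead is that “much more target forms and less starting material remains to attack it”.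

The simulation gives eta first, with gamma 52.6%, alpha 51.2%, epsilon 51.7% and eta 62.7%. Eta leads gamma by 10 percentage points, and gamma leads alpha by 1.4 points, less than the margin, so the timer wins. Eta holds 73.4% of its starting material at 15.0 min, while my figure held the whole charge, and that end level, put in the sum for the whole stretch after the warm-up, gives 63.6%. The doser's lever does work as an amount: with all else held, alpha's answer has moved 5 points at a charge of 16.9 mM or 23.6 mM of starting material.

Now take the neighbour of alpha kept at 25 °C, with amounts and time held. Warming raises the attack constant to 0.116 M⁻¹ s⁻¹, so the exposure over 15 min becomes 2.10 and the sum gives a share of 6.55%. In that neighbour, >99.9% of the starting material is still there at the end, as the sum assumes. The simulated share of the neighbour is 6.30%.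

The rate constants were drawn at random within sensible limits; the rest is arithmetic.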